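In a one-step world, Q and J at equal charge run to full Z, but the summer flask stands at 91.1% Z at 5.00 d with Q at 0%, and the noon flask, with 1.5 equiv of J, reaches 98.0%. So the step looks reversible, and the bench question is where it ends after warming.

| flask | Q | J | temperature | remark | time |
|---|---|---|---|---|---|
| summer | 0.14 M | 1 equiv (fed, over 4.0 d) | −15 °C | run made earlier; the fed solution adds 0.25 times the starting volume |  |
| spring | 0.22 M | 1 equiv (fed, over 4.0 d) | 0 °C | run made earlier; the fed solution adds 0.25 times the starting volume |  |
| noon | 0.10 M | 1.5 equiv (fed, over 4.0 d) | −15 °C | run made earlier; the fed solution adds 0.25 times the starting volume |  |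
| green | 0.10 M | 1.00 equiv (fed, over 4.0 d) |  | at −10 °C until 4.0 d, from then on at 10 °C; the fed solution adds 0.25 times the starting volume | 6.0 d |
| ochre | 0.10 M | 1.00 equiv (fed, over 15 d) |  | at −10 °C throughout; the fed solution adds 0.25 times the starting volume | 6.0 d |

| run | time / d | Z / % | Q / % |
|---|---|---|---|
| summer | 0.417 | 5.2 | 85.6 |
| summer | 1.25 | 25.0 | 66.3 |
| summer | 2.00 | 42.0 | 47.8 |
| summer | 3.00 | 64.9 | 24.0 |
| summer | 5.00 | 91.1 | 0 |
| spring | 0.250 | 3.7 | 92.8 |
| spring | 0.500 | 9.2 | 86.8 |
| spring | 0.833 | 17.2 | 78.7 |
| spring | 1.67 | 33.5 | 61.5 |
| spring | 3.00 | 56.4 | 36.3 |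
| noon | 0.417 | 7.4 | 79.6 |
| noon | 0.833 | 22.2 | 66.3 |
| noon | 1.25 | 37.0 | 51.0 |
| noon | 2.50 | 80.8 | 5.8 |
| noon | 5.00 | 98.0 | 0.2 |

(readings scatter by 0.3 percentage points)

- charges are per starting volume, the dose included; the dosed solution carries all of it
- given per volume of solution although it is solid: Q
- at the start none of Q is in solution
- what has only dissolved of Q counts as not reacted
- percentages count the whole charge, also what has not yet gone in

1. which of the two ends with the higher amount of Z, in percent of the Q charged ("neither" if they lie within 2 percentage points) (green / ochre / neither)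
2. Z at the end, in percent of the Q charged, green
3. Z at the end, in percent of the Q charged, ochre

The number to find is the end quotient: Z squared over dissolved Q times free J, all as shares of the Q charged. This assumes one by-product per link, so the volume cancels. Dissolved Q is what Z and solid Q leave missing, and free J is what has been fed minus Z. As readings, summer gives 105 and noon 103 at −15 °C, from different J charges. Spring at 0 °C gives 23.4 at 3.00 d, a reading taken earlier than the end of its feed at 4.0 d, so it is probably a low figure. A straight line of the logarithm against temperature then gives 8.63, my estimate of the end quotient at 10 °C.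

At equal charge, with J fully fed and solid Q gone, end Z is the root of this quotient over one plus that root, so my reckoning puts green at about 74.6%. Green warm has 2.00 d, longer than the 1.00 d after which cold summer already matched noon, so this is thermodynamic control. One number is not enough for ochre: only 40.0% of its J is in at 6.0 d, so J is the limiting reagent and Z must stay below that share.

The forecast says green, with 90% for green and 34% for ochre, holding that “Warming then adds little because J is gone”. For green it stands 15 percentage points above my figure.

The flask gives green: green 79.6%, ochre 38.1%.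

    Q ⇌ E, rate k1*(cs1 - [E]) while solid is left; crystals form when [E] > cs1 (solubility = 18.0 mM, k = 6.10 × 10⁻⁵ s⁻¹)
    E + J ⇌ Z + L (K = 65.0, k = 0.00620 M⁻¹ s⁻¹, Ea = 53.0 kJ mol⁻¹, ΔH = −45.0 kJ mol⁻¹)
    (constants at −10 °C)

Green holds Z at 87.9% at 4.00 d, falls to 79.6% at 6.00 d, and shows 79.6% at 60.0 d. Its end quotient is 15.2, higher than the reckoned 8.63. The neighbouring flask is green with 0.400 equiv of J, and at 6.00 d it keeps solid Q at 41.3% with E at 22.5%. Setting Z squared over E times J charge minus Z equal to 8.63 gives Z of 34.0%. The neighbouring flask gives 36.2%.

The earlier runs and the new flask come from a simulation with made-up constants.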